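The readings come from a simulation with made-up constants; noise was put on by code.

In this closed, stirred vessel at constant temperature, first end groups react with second end groups while scavenger is present, and the readings follow links and free first end groups.

| setting | Saturday's | Sunday's | flask |
|---|---|---|---|
| first end groups | 0.050 M | 0.075 M | 0.050 M |
| second end groups | 1.05 equiv | 1.05 equiv | 1.05 equiv |
| scavenger | 0.30 equiv | 0.30 equiv | 0.300 equiv |
| remark | the very flask that is asked about, followed so far | run made earlier |  |
| time |  |  | 6.0 min |

| run | time / min | links / % | first end groups / % |
|---|---|---|---|
| Saturday's | 0.500 | 18.1 | 72.7 |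
| Saturday's | 1.00 | 30.2 | 59.6 |
| Saturday's | 1.50 | 38.7 | 51.4 |
| Saturday's | 2.00 | 45.1 | 44.1 |
| Saturday's | 2.50 | 50.1 | 39.6 |
| Saturday's | 3.00 | 53.4 | 34.9 |
| Sunday's | 0.250 | 15.0 | 76.7 |
| Sunday's | 0.833 | 33.3 | 53.0 |
| Sunday's | 1.33 | 44.4 | 42.6 |
| Sunday's | 2.50 | 57.9 | 28.7 |
| Sunday's | 3.00 | 60.6 | 25.9 |
| Sunday's | 4.00 | 64.5 | 21.3 |

(standard deviation of a reading: 0.5 percentage points)

* links present at 6.0 min, in percent of the first end groups charged
* first end groups present at 6.0 min, in percent of the first end groups charged

- a reading of first end groups is of its free form alone

At the last reading of Saturday's flask, 11.7% of the charge reads as neither links nor free first end groups. This missing share (the mass-balance gap), the charge minus links minus free first end groups, reads 10.2% at 1.00 min, each reading being good to 0.5 percentage points, and I choose to freeze it at its last value.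

Two extreme versions of Saturday's flask give me a bracket for the links at 6.0 min. If links stop now, they stay at 53.4%. If they follow plain second order from the first reading, with rate constant times charge 0.442 /min, they reach 72.6%. But that law already overshoots at 3.00 min, giving 57.0%, while the last interval still adds 3.3 points, so I expect the flask between the two. Sunday's last reading has the same product of concentration and time and shows 64.5% links, inside the bracket. I take that value, and the frozen share then leaves 23.8% first end groups.

The forecast, seeing a sum that “drifts down only slowly”, gives 64% links (61.5% to 66.5%) and 24% first end groups (21.5% to 26%), slightly different from mine.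

The flask gives 64.7% links and 23.5% first end groups, inside both ranges, and the gap is 11.8% against the frozen 11.7%.

    first end groups → decomposition product (k = 2.30 × 10⁻⁶ /s)
    scavenger + released group → scavenged by-product (k = 3.80 /M/s)
    first end groups + second end groups ⇌ links + released group (K = 2.60, k = 0.150 /M/s)
    first end groups + released group ⇌ idle adduct, settled at all times (K = 44.0 /M)

In the asked flask at 6.00 min the idle adduct stands at 11.8%. In the neighbouring flask with 0.420 equiv of second end groups, the same subtraction on 35.3% links and 59.8% first end groups leaves 4.96%, less than the frozen share, and its idle adduct stands at 4.90%.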